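The route rests on building the cyclohexene of the acyl half (ring B) not as a six-membered ring but by contraction of an achiral ten-membered dienyl lactone. An enantioselective Ireland–Claisen rearrangement of this lactone forms the C-1–C-6 bond of ring B and sets both stereocentres cis in one operation. It exploits that C-1, allylic to C-2=C-3, is a masked lactone α-carbon and that C-6 is the terminus of a 2-methylallyl ester, a latent isopropyl group. The acid so formed is extended by Wittig olefination and joined, by carboxylate opening of a spiro-epoxide, to the lactone half, which comes from (S)-cryptone by Diels–Alder annulation and oxidative ring cleavage.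

Key step: step 8

Assumption: the ketene acetal is taken to form with C-4 cis to O-1 (the geometry that spares the ten-membered ring a second trans ring olefin), and the bromoborane enantiomer used is the one that favours the chair transition state that leads to (1S,6R)-14.

Step 1
Reactants: 1 2-(but-3-yn-1-yloxy)tetrahydro-2H-pyran
Product: 3 5-(tetrahydro-2H-pyran-2-yloxy)pent-2-yn-1-ol, via lithium acetylide 2 (not isolated)
Conditions: n-BuLi, THF, −78 °C; (CH2O)n, −78 °C to rt; H2O
Reagents that add atoms: formaldehyde (as paraformaldehyde), C=O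
Why: Alkynylation of formaldehyde by the lithium acetylide should give the propargylic alcohol whose hydroxyl directs the next step; no stereocentre is formed.

Step 2
Reactants: 3 5-(tetrahydro-2H-pyran-2-yloxy)pent-2-yn-1-ol; 4 5-bromo-2-methylpent-2-ene
Product: 6 (2E)-2-(4-methylpent-3-en-1-yl)-5-(tetrahydro-2H-pyran-2-yloxy)pent-2-en-1-ol, via (4-methylpent-3-en-1-yl)magnesium bromide 5 (not isolated)
Conditions: 4 (3 equiv), Mg, THF, rt; then 3, CuI (10 mol %), THF, reflux; H2O
Reagents that add atoms: none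
Why: Copper-catalysed anti-carbomagnesiation of the propargylic alkoxide delivers the alkyl group to C-2 and magnesium to C-3 within a five-membered alkenylmagnesium alkoxide chelate, so protonation should leave the new chain cis to the C-4 chain, that is the (2E) trisubstituted olefin that becomes C-2=C-3 of ring B.

Step 3
Reactants: 6 (2E)-2-(4-methylpent-3-en-1-yl)-5-(tetrahydro-2H-pyran-2-yloxy)pent-2-en-1-ol
Product: 7 tert-butyl{[(2E)-2-(4-methylpent-3-en-1-yl)-5-(tetrahydro-2H-pyran-2-yloxy)pent-2-en-1-yl]oxy}diphenylsilane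
Conditions: t-BuPh2SiCl, imidazole, DMF, rt
Reagents that add atoms: tert-butyl(chloro)diphenylsilane, CC(C)(C)[Si](Cl)(c1ccccc1)c1ccccc1
Why: Silylation of the primary allylic alcohol (imidazole catalysis) gives a bulky silyl ether that should survive all later acidic, basic and reducing steps.

Step 4
Reactants: 7 tert-butyl{[(2E)-2-(4-methylpent-3-en-1-yl)-5-(tetrahydro-2H-pyran-2-yloxy)pent-2-en-1-yl]oxy}diphenylsilane
Product: 8 (3E)-4-({[tert-butyl(diphenyl)silyl]oxy}methyl)-8-methylnona-3,7-dien-1-ol
Conditions: pyridinium p-toluenesulfonate (10 mol %), MeOH, 40 °C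
Reagents that add atoms: none
Why: Acid-catalysed transacetalisation to methanol removes the tetrahydropyranyl group while the tert-butyldiphenylsilyl ether is inert under these mild conditions.

Step 5
Reactants: 8 (3E)-4-({[tert-butyl(diphenyl)silyl]oxy}methyl)-8-methylnona-3,7-dien-1-ol
Product: 10 (3E)-4-({[tert-butyl(diphenyl)silyl]oxy}methyl)-8-methylnona-3,7-dienoic acid, via aldehyde 9 (not isolated)
Conditions: 2,2,6,6-tetramethylpiperidin-1-oxyl (20 mol %), PhI(OAc)2 (2.5 equiv), MeCN/pH 7 buffer, rt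
Reagents that add atoms: water, O
Why: Nitroxyl-catalysed (oxoammonium) oxidation of the primary alcohol proceeds through the aldehyde hydrate to the acid under neutral buffer, which should keep the β,γ-olefin in place and in its (3E) geometry.

Step 6
Reactants: 10 (3E)-4-({[tert-butyl(diphenyl)silyl]oxy}methyl)-8-methylnona-3,7-dienoic acid
Product: 11 (3E,7E)-4-({[tert-butyl(diphenyl)silyl]oxy}methyl)-9-hydroxy-8-methylnona-3,7-dienoic acid
Conditions: SeO2 (0.3 equiv), t-BuOOH, salicylic acid (10 mol %), CH2Cl2, rt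
Reagents that add atoms: tert-butyl hydroperoxide, CC(C)(C)OO
Why: Selenium dioxide allylic oxidation (ene reaction then [2,3]-sigmatropic shift) attacks the electron-rich terminal trisubstituted olefin at its (E)-methyl group, the 3,4-olefin being deactivated by its allylic silyloxy and carboxymethyl substituents.

Step 7
Reactants: 11 (3E,7E)-4-({[tert-butyl(diphenyl)silyl]oxy}methyl)-9-hydroxy-8-methylnona-3,7-dienoic acid
Product: 12 (4E,8E)-5-({[tert-butyl(diphenyl)silyl]oxy}methyl)-9-methyl-3,6,7,10-tetrahydro-2H-oxecin-2-one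
Conditions: PPh3, diisopropyl azodicarboxylate, toluene (0.002 M, slow addition), 0 °C to rt
Reagents that add atoms: none
Why: Mitsunobu macrolactonisation activates the primary allylic alcohol, not the acid, so the carboxylate closes the ten-membered ring by SN2 displacement without risk of conjugating the β,γ-olefin; no stereocentre is involved and both olefin geometries are kept.

Step 8
Reactants: 12 (4E,8E)-5-({[tert-butyl(diphenyl)silyl]oxy}methyl)-9-methyl-3,6,7,10-tetrahydro-2H-oxecin-2-one
Product: 14 (1S,6R)-3-({[tert-butyl(diphenyl)silyl]oxy}methyl)-6-(prop-1-en-2-yl)cyclohex-2-ene-1-carboxylic acid, via boron ketene acetal 13 (not isolated)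
Conditions: trans-2-bromo-1,3-bis{[3,5-bis(trifluoromethyl)phenyl]sulfonyl}-4,5-diphenyl-1,3,2-diazaborolidine (1.3 equiv; enantiomer chosen for (1S,6R)-14), i-Pr2NEt, CH2Cl2, −78 °C to 4 °C; H2O
Reagents that add atoms: none
Why: Soft enolisation of the doubly activated α-CH2 (lactone C-3, flanked by the carbonyl and the 4,5-olefin) by the bromoborane and amine gives boron ketene acetal 13, whose O-allyl unit (O-1, C-10, C-9=C-8) undergoes a suprafacial [3,3]-sigmatropic shift that breaks O-1–C-10 and forms C-3–C-8, which is the C-1–C-6 bond of the cyclohexene. The closest known reaction type is the Ireland–Claisen ring contraction of macrocyclic allylic lactones, including its enantioselective variant through a chiral boron enolate. The six-membered carbocycle is closed by ring contraction (ten to six) through a pericyclic array fused to the forming ring, so exo/endo ring-closure labels do not apply. With C-4 cis to O-1 on the ketene acetal (pseudo-axial) and C-7 trans to C-10 on the (E)-olefin (pseudo-equatorial), the chair-like array is cis-fused to the forming ring, as in the Cope rearrangement of an (E,Z)-cyclodeca-1,5-diene, so C-1 (carboxyl) and C-6 (isopropenyl) are set cis by the ring constraint, and their absolute configuration by the C2-symmetric bis-sulfonamide ligand on boron, which differentiates the two enantiomeric chair transition states. The step needs α- and not γ-bond formation of the dienolate with the 4,5-olefin left in place: only the α-carbon belongs to the [3,3] array, and the geometry of that olefin (C-3 and C-6 cis) is what lets the tether close to a six-membered ring. No other acidic C–H is present, so enolisation elsewhere is not expected.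

Step 9
Reactants: 14 (1S,6R)-3-({[tert-butyl(diphenyl)silyl]oxy}methyl)-6-(prop-1-en-2-yl)cyclohex-2-ene-1-carboxylic acid
Product: 15 (1R,6S)-3-({[tert-butyl(diphenyl)silyl]oxy}methyl)-6-(propan-2-yl)cyclohex-2-ene-1-carboxylic acid
Conditions: H2 (1 atm), RhCl(PPh3)3 (5 mol %), benzene/EtOH, rt
Reagents that add atoms: none
Why: Homogeneous hydrogenation with RhCl(PPh3)3 reduces the unhindered 1,1-disubstituted olefin much faster than the trisubstituted ring olefin, turning isopropenyl into isopropyl without touching either stereocentre (the descriptors change only because the priorities change).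

Step 10
Reactants: 15 (1R,6S)-3-({[tert-butyl(diphenyl)silyl]oxy}methyl)-6-(propan-2-yl)cyclohex-2-ene-1-carboxylic acid
Product: 16 [(1R,6S)-3-({[tert-butyl(diphenyl)silyl]oxy}methyl)-6-(propan-2-yl)cyclohex-2-en-1-yl]methanol
Conditions: LiAlH4, THF, 0 °C; H2O
Reagents that add atoms: none
Why: Hydride reduction of the carboxylic acid gives the primary alcohol; the stereocentres are not enolisable at this oxidation level and the silyl ether tolerates LiAlH4 at 0 °C.

Step 11
Reactants: 17 methyl (triphenyl-λ5-phosphanylidene)acetate; 18 (chloromethoxy)tri(propan-2-yl)silane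
Product: 20 methyl 3-{[tri(propan-2-yl)silyl]oxy}-2-(triphenyl-λ5-phosphanylidene)propanoate, via phosphonium chloride 19 (not isolated)
Conditions: 17 (2 equiv), 18 (1 equiv), CH2Cl2, 0 °C to rt
Reagents that add atoms: none
Why: C-Alkylation of the stabilised phosphorus ylide by the reactive α-chloro ether followed by transylidation (the second equivalent of 17 acts as base) gives the α-(silyloxymethyl) ylide.

Step 12
Reactants: 16 [(1R,6S)-3-({[tert-butyl(diphenyl)silyl]oxy}methyl)-6-(propan-2-yl)cyclohex-2-en-1-yl]methanol; 20 methyl 3-{[tri(propan-2-yl)silyl]oxy}-2-(triphenyl-λ5-phosphanylidene)propanoate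
Product: 22 methyl (2E)-3-[(1R,6S)-3-({[tert-butyl(diphenyl)silyl]oxy}methyl)-6-(propan-2-yl)cyclohex-2-en-1-yl]-2-({[tri(propan-2-yl)silyl]oxy}methyl)prop-2-enoate, via aldehyde 21 (not isolated)
Conditions: Dess–Martin periodinane, NaHCO3, CH2Cl2, 0 °C; then 20, toluene, 50 °C
Reagents that add atoms: none
Why: Dess–Martin oxidation under bicarbonate buffer followed directly by Wittig olefination with the stabilised α-substituted ylide should give the (2E)-enoate (ester anti to the ring), the β,γ-unsaturated α-branched aldehyde being consumed without base and thus without epimerisation at C-1.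

Step 13
Reactants: 22 methyl (2E)-3-[(1R,6S)-3-({[tert-butyl(diphenyl)silyl]oxy}methyl)-6-(propan-2-yl)cyclohex-2-en-1-yl]-2-({[tri(propan-2-yl)silyl]oxy}methyl)prop-2-enoate
Product: 23 (2E)-3-[(1R,6S)-3-({[tert-butyl(diphenyl)silyl]oxy}methyl)-6-(propan-2-yl)cyclohex-2-en-1-yl]-2-({[tri(propan-2-yl)silyl]oxy}methyl)prop-2-enoic acid
Conditions: LiOH, THF/MeOH/H2O, 40 °C; then aq. HCl to pH 3, 0 °C
Reagents that add atoms: lithium hydroxide, [Li+].[OH-]
Why: Saponification of the methyl ester with LiOH; the silyl ethers are stable, the α-carbon carries no hydrogen and the γ-hydrogen at C-1 is not acidic enough for hydroxide, so neither elimination nor olefin migration is expected.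

Step 14
Reactants: 24 3-methylbutanal; 25 but-3-en-2-one
Product: 27 (4S)-4-(propan-2-yl)cyclohex-2-en-1-one, via keto aldehyde 26 (not isolated)
Conditions: (S)-2-[diphenyl(trimethylsilyloxy)methyl]pyrrolidine (5 mol %), ethyl 3,4-dihydroxybenzoate (20 mol %), neat, 4 °C; then LiOH (10 mol %), i-PrOH, rt
Reagents that add atoms: none
Why: Enamine-catalysed Michael addition of the aldehyde to the enone, with the diarylsilyloxymethyl group of the (S)-pyrrolidine shielding one face of the enamine, sets the isopropyl-bearing stereocentre as (S), and base-mediated aldol condensation (Robinson-type annulation) then closes the cyclohexenone.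

Step 15
Reactants: 27 (4S)-4-(propan-2-yl)cyclohex-2-en-1-one; 28 (1E)-3-{[tert-butyl(dimethyl)silyl]oxy}-N,N-dimethylbuta-1,3-dien-1-amine
Product: 29 cis-fused 6-{[tert-butyl(dimethyl)silyl]oxy}-8-(dimethylamino)-4-(propan-2-yl)-3,4,4a,5,8,8a-hexahydronaphthalen-1(2H)-one (H-4a and H-8a syn to the isopropyl group, NMe2 anti to H-8a)
Conditions: toluene, 90 °C, sealed tube
Reagents that add atoms: none
Why: Diels–Alder reaction of the electron-rich aminosiloxy diene with the enone: the nucleophilic CH2 terminus bonds to the β-carbon, the diene adds suprafacially to the face anti to the neighbouring isopropyl group, giving the cis-fused bicycle with both ring-fusion hydrogens syn to isopropyl (endo amine).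

Step 16
Reactants: 29 cis-fused 6-{[tert-butyl(dimethyl)silyl]oxy}-8-(dimethylamino)-4-(propan-2-yl)-3,4,4a,5,8,8a-hexahydronaphthalen-1(2H)-one
Product: 30 spiro-epoxide of 29 at C-1 (oxirane CH2 syn, oxirane oxygen anti to H-8a and to the isopropyl group)
Conditions: Me3S+ I−, KN(SiMe3)2, THF, −10 °C to 0 °C
Reagents that add atoms: trimethylsulfonium iodide, C[S+](C)C.[I-]
Why: Corey–Chaykovsky epoxidation: the small sulfonium ylide attacks the ketone along the axial trajectory anti to the axial C-8a–C-8 bond of the cis-fused bicycle and closes irreversibly, placing the oxirane CH2 syn and the oxygen anti to the isopropyl face, which is the configuration of the future tertiary carbinol.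

Step 17
Reactants: 30 spiro-epoxide of 29 at C-1
Product: 33 cis-fused 4'-(propan-2-yl)-3',4',4a',5'-tetrahydro-2'H-spiro[oxirane-2,1'-naphthalen]-6'(8a'H)-one, via amino ketone 31 (not isolated), via ammonium iodide 32 (not isolated)
Conditions: Bu4NF, AcOH, THF, 0 °C; then MeI, K2CO3, MeCN, rt
Reagents that add atoms: none
Why: Fluoride cleaves the silyl enol ether to the β-amino ketone, and N-methylation followed by base-induced E1cB (Hofmann-type) elimination of trimethylamine unveils the enone without acid, which the epoxide would not tolerate.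

Step 18
Reactants: 33 cis-fused 4'-(propan-2-yl)-3',4',4a',5'-tetrahydro-2'H-spiro[oxirane-2,1'-naphthalen]-6'(8a'H)-one
Product: 35 cis-fused 4'-(propan-2-yl)-3',4',4a',8a'-tetrahydro-2'H-spiro[oxirane-2,1'-naphthalen]-6'-yl trifluoromethanesulfonate, via potassium dienolate 34 (not isolated)
Conditions: KN(SiMe3)2, THF, −78 °C; PhNTf2, −78 °C to 0 °C; H2O
Reagents that add atoms: N-phenylbis(trifluoromethanesulfonimide), O=S(=O)(N(c1ccccc1)S(=O)(=O)C(F)(F)F)C(F)(F)F
Why: Kinetic deprotonation at the α'-CH2 (C-5') gives the cross-conjugated dienolate, which is trapped on oxygen by the triflimide as the 2-triflyloxy-1,3-diene; low temperature avoids γ-deprotonation at the ring-fusion carbon and hence epimerisation.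

Step 19
Reactants: 35 cis-fused 4'-(propan-2-yl)-3',4',4a',8a'-tetrahydro-2'H-spiro[oxirane-2,1'-naphthalen]-6'-yl trifluoromethanesulfonate
Product: 36 2-(trimethylsilyl)ethyl cis-fused 4'-(propan-2-yl)-3',4',4a',8a'-tetrahydro-2'H-spiro[oxirane-2,1'-naphthalene]-6'-carboxylate
Conditions: Pd(OAc)2 (5 mol %), PPh3 (10 mol %), CO (1 atm), Me3SiCH2CH2OH, Et3N, DMF, 50 °C
Reagents that add atoms: carbon monoxide, [C-]#[O+]; 2-(trimethylsilyl)ethanol, C[Si](C)(C)CCO
Why: Palladium-catalysed alkoxycarbonylation of the enol triflate (oxidative addition to zerovalent palladium, CO insertion, alcoholysis of the acylpalladium species) installs the carboxyl carbon as a fluoride-labile ester.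

Step 20
Reactants: 36 2-(trimethylsilyl)ethyl cis-fused 4'-(propan-2-yl)-3',4',4a',8a'-tetrahydro-2'H-spiro[oxirane-2,1'-naphthalene]-6'-carboxylate
Product: 38 methyl 5-{(1E)-2-formyl-3-oxo-3-[2-(trimethylsilyl)ethoxy]prop-1-en-1-yl}-6-(propan-2-yl)-1-oxaspiro[2.5]octane-4-carboxylate (ring configuration as in 36), via methoxy hydroperoxide 37 (not isolated)
Conditions: O3, NaHCO3, CH2Cl2/MeOH, −78 °C (dye end-point); then Ac2O, Et3N, 0 °C to rt
Reagents that add atoms: ozone, [O-][O+]=O; methanol, CO
Why: Ozone attacks the more electron-rich cis-disubstituted olefin, the primary ozonide should fragment with the carbonyl oxide on C-8' (remote from the ester-bearing carbon), methanol traps it as the methoxy hydroperoxide, and acetylation–elimination turns this terminus into the methyl ester while the other stays an aldehyde; the acrylate olefin keeps its ring-derived geometry (formyl cis to the ring).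

Step 21
Reactants: 38 methyl 5-{(1E)-2-formyl-3-oxo-3-[2-(trimethylsilyl)ethoxy]prop-1-en-1-yl}-6-(propan-2-yl)-1-oxaspiro[2.5]octane-4-carboxylate
Product: 40 2-(trimethylsilyl)ethyl cis-fused 1-oxo-6-(propan-2-yl)-1,5a,6,7,8,9a-hexahydro-3H-spiro[2-benzoxepine-9,2'-oxirane]-4-carboxylate, via hydroxy ester 39 (not isolated)
Conditions: NaBH4, CeCl3·7H2O, MeOH, −40 °C; H2O; then Bu2SnO (10 mol %), toluene, 4 Å MS, 90 °C
Reagents that add atoms: none
Why: Luche 1,2-reduction of the aldehyde gives the allylic alcohol, which the olefin geometry holds close to the cis ester, so tin-catalysed transesterification closes the seven-membered lactone with loss of methanol under neutral conditions.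

Step 22
Reactants: 40 2-(trimethylsilyl)ethyl cis-fused 1-oxo-6-(propan-2-yl)-1,5a,6,7,8,9a-hexahydro-3H-spiro[2-benzoxepine-9,2'-oxirane]-4-carboxylate; 23 (2E)-3-[(1R,6S)-3-({[tert-butyl(diphenyl)silyl]oxy}methyl)-6-(propan-2-yl)cyclohex-2-en-1-yl]-2-({[tri(propan-2-yl)silyl]oxy}methyl)prop-2-enoic acid
Product: 41 fully protected target: 9-hydroxy-9-(acyloxymethyl) lactone in which the acyl group is that of 23 and the ring acid is the 2-(trimethylsilyl)ethyl ester
Conditions: 23 (1.2 equiv), Cs2CO3 (0.3 equiv), DMF, 70 °C; H2O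
Reagents that add atoms: none
Why: SN2 opening of the 2,2-disubstituted epoxide by the caesium carboxylate occurs at the unhindered CH2, forming the ester and liberating the tertiary alcohol with retention at the quaternary carbon.

Step 23
Reactants: 41 fully protected target
Product: 42 CNP0361406.6
Conditions: Bu4NF (6 equiv), THF, 0 °C to rt; then aq. HCl to pH 3
Reagents that add atoms: none
Why: Fluoride removes both silyl ethers and fragments the 2-(trimethylsilyl)ethyl ester (β-elimination to ethene) in one operation, leaving the lactone and the acyclic ester untouched.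

Compound list

1 | 2-(but-3-yn-1-yloxy)tetrahydro-2H-pyran | C#CCCOC1CCCCO1 | starting material
2 | [4-(tetrahydro-2H-pyran-2-yloxy)but-1-yn-1-yl]lithium | [Li]C#CCCOC1CCCCO1 | intermediate
3 | 5-(tetrahydro-2H-pyran-2-yloxy)pent-2-yn-1-ol | OCC#CCCOC1CCCCO1 | intermediate
4 | 5-bromo-2-methylpent-2-ene | CC(C)=CCCBr | starting material
5 | (4-methylpent-3-en-1-yl)magnesium bromide | CC(C)=CCC[Mg]Br | intermediate
6 | (2E)-2-(4-methylpent-3-en-1-yl)-5-(tetrahydro-2H-pyran-2-yloxy)pent-2-en-1-ol | OC/C(CCC=C(C)C)=C/CCOC1CCCCO1 | intermediate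
7 | tert-butyl{[(2E)-2-(4-methylpent-3-en-1-yl)-5-(tetrahydro-2H-pyran-2-yloxy)pent-2-en-1-yl]oxy}diphenylsilane | CC(C)(C)[Si](c1ccccc1)(c1ccccc1)OC/C(CCC=C(C)C)=C/CCOC1CCCCO1 | intermediate
8 | (3E)-4-({[tert-butyl(diphenyl)silyl]oxy}methyl)-8-methylnona-3,7-dien-1-ol | CC(C)(C)[Si](c1ccccc1)(c1ccccc1)OC/C(CCC=C(C)C)=C/CCO | intermediate
9 | (3E)-4-({[tert-butyl(diphenyl)silyl]oxy}methyl)-8-methylnona-3,7-dienal | CC(C)(C)[Si](c1ccccc1)(c1ccccc1)OC/C(CCC=C(C)C)=C/CC=O | intermediate
10 | (3E)-4-({[tert-butyl(diphenyl)silyl]oxy}methyl)-8-methylnona-3,7-dienoic acid | CC(C)(C)[Si](c1ccccc1)(c1ccccc1)OC/C(CCC=C(C)C)=C/CC(O)=O | intermediate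
11 | (3E,7E)-4-({[tert-butyl(diphenyl)silyl]oxy}methyl)-9-hydroxy-8-methylnona-3,7-dienoic acid | CC(C)(C)[Si](c1ccccc1)(c1ccccc1)OC/C(CC/C=C(\C)CO)=C/CC(O)=O | intermediate
12 | (4E,8E)-5-({[tert-butyl(diphenyl)silyl]oxy}methyl)-9-methyl-3,6,7,10-tetrahydro-2H-oxecin-2-one (ten-membered lactone; ring bonds cis at C-4=C-5, trans at C-8=C-9) | CC(C)(C)[Si](c1ccccc1)(c1ccccc1)OC/C1=C/CC(=O)OC/C(C)=C/CC1 | intermediate
13 | boron ketene acetal of 12 (O-bound trans-1,3-bis{[3,5-bis(trifluoromethyl)phenyl]sulfonyl}-4,5-diphenyl-1,3,2-diazaborolidin-2-yl enolate; C-2=C-3 with C-4 cis to O-1; one ligand enantiomer, its stereocentres left unspecified in the SMILES) | CC(C)(C)[Si](c1ccccc1)(c1ccccc1)OC/C1=C/C=C(/OB2N(S(=O)(=O)c3cc(cc(c3)C(F)(F)F)C(F)(F)F)C(c3ccccc3)C(c3ccccc3)N2S(=O)(=O)c2cc(cc(c2)C(F)(F)F)C(F)(F)F)OC/C(C)=C/CC1 | intermediate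
14 | (1S,6R)-3-({[tert-butyl(diphenyl)silyl]oxy}methyl)-6-(prop-1-en-2-yl)cyclohex-2-ene-1-carboxylic acid (cis) | OC(=O)[C@H]1C=C(CO[Si](c2ccccc2)(c2ccccc2)C(C)(C)C)CC[C@H]1C(C)=C | intermediate
15 | (1R,6S)-3-({[tert-butyl(diphenyl)silyl]oxy}methyl)-6-(propan-2-yl)cyclohex-2-ene-1-carboxylic acid (cis) | OC(=O)[C@H]1C=C(CO[Si](c2ccccc2)(c2ccccc2)C(C)(C)C)CC[C@H]1C(C)C | intermediate
16 | [(1R,6S)-3-({[tert-butyl(diphenyl)silyl]oxy}methyl)-6-(propan-2-yl)cyclohex-2-en-1-yl]methanol | OC[C@H]1C=C(CO[Si](c2ccccc2)(c2ccccc2)C(C)(C)C)CC[C@H]1C(C)C | intermediate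
17 | methyl (triphenyl-λ5-phosphanylidene)acetate | COC(=O)C=P(c1ccccc1)(c1ccccc1)c1ccccc1 | starting material
18 | (chloromethoxy)tri(propan-2-yl)silane | CC(C)[Si](OCCl)(C(C)C)C(C)C | starting material
19 | (1-methoxy-1-oxo-3-{[tri(propan-2-yl)silyl]oxy}propan-2-yl)(triphenyl)phosphonium chloride | COC(=O)C(CO[Si](C(C)C)(C(C)C)C(C)C)[P+](c1ccccc1)(c1ccccc1)c1ccccc1.[Cl-] | intermediate
20 | methyl 3-{[tri(propan-2-yl)silyl]oxy}-2-(triphenyl-λ5-phosphanylidene)propanoate | COC(=O)C(CO[Si](C(C)C)(C(C)C)C(C)C)=P(c1ccccc1)(c1ccccc1)c1ccccc1 | intermediate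
21 | (1R,6S)-3-({[tert-butyl(diphenyl)silyl]oxy}methyl)-6-(propan-2-yl)cyclohex-2-ene-1-carbaldehyde | O=C[C@H]1C=C(CO[Si](c2ccccc2)(c2ccccc2)C(C)(C)C)CC[C@H]1C(C)C | intermediate
22 | methyl (2E)-3-[(1R,6S)-3-({[tert-butyl(diphenyl)silyl]oxy}methyl)-6-(propan-2-yl)cyclohex-2-en-1-yl]-2-({[tri(propan-2-yl)silyl]oxy}methyl)prop-2-enoate | COC(=O)/C(CO[Si](C(C)C)(C(C)C)C(C)C)=C/[C@H]1C=C(CO[Si](c2ccccc2)(c2ccccc2)C(C)(C)C)CC[C@H]1C(C)C | intermediate
23 | (2E)-3-[(1R,6S)-3-({[tert-butyl(diphenyl)silyl]oxy}methyl)-6-(propan-2-yl)cyclohex-2-en-1-yl]-2-({[tri(propan-2-yl)silyl]oxy}methyl)prop-2-enoic acid | OC(=O)/C(CO[Si](C(C)C)(C(C)C)C(C)C)=C/[C@H]1C=C(CO[Si](c2ccccc2)(c2ccccc2)C(C)(C)C)CC[C@H]1C(C)C | intermediate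
24 | 3-methylbutanal | CC(C)CC=O | starting material
25 | but-3-en-2-one | CC(=O)C=C | starting material
26 | (2S)-5-oxo-2-(propan-2-yl)hexanal | CC(C)[C@@H](C=O)CCC(C)=O | intermediate
27 | (4S)-4-(propan-2-yl)cyclohex-2-en-1-one ((S)-cryptone) | CC(C)[C@@H]1CCC(=O)C=C1 | intermediate
28 | (1E)-3-{[tert-butyl(dimethyl)silyl]oxy}-N,N-dimethylbuta-1,3-dien-1-amine | CN(C)/C=C/C(=C)O[Si](C)(C)C(C)(C)C | starting material
29 | cis-fused 6-{[tert-butyl(dimethyl)silyl]oxy}-8-(dimethylamino)-4-(propan-2-yl)-3,4,4a,5,8,8a-hexahydronaphthalen-1(2H)-one (H-4a, H-8a syn to isopropyl; NMe2 anti to H-8a) | CC(C)[C@@H]1CCC(=O)[C@H]2[C@@H](N(C)C)C=C(O[Si](C)(C)C(C)(C)C)C[C@@H]12 | intermediate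
30 | spiro-epoxide of 29 at C-1 (oxirane CH2 syn, oxygen anti to H-8a and isopropyl) | CC(C)[C@@H]1CC[C@]3(CO3)[C@H]2[C@@H](N(C)C)C=C(O[Si](C)(C)C(C)(C)C)C[C@@H]12 | intermediate
31 | 8'-(dimethylamino)-6'-oxo analogue of 30 (β-amino ketone, silyl enol ether cleaved) | CC(C)[C@@H]1CC[C@]3(CO3)[C@H]2[C@@H](N(C)C)CC(=O)C[C@@H]12 | intermediate
32 | N-methyl quaternary ammonium iodide of 31 | CC(C)[C@@H]1CC[C@]3(CO3)[C@H]2[C@@H]([N+](C)(C)C)CC(=O)C[C@@H]12.[I-] | intermediate
33 | cis-fused 4'-(propan-2-yl)-3',4',4a',5'-tetrahydro-2'H-spiro[oxirane-2,1'-naphthalen]-6'(8a'H)-one (ring configuration as in 30) | CC(C)[C@@H]1CC[C@]3(CO3)[C@H]2C=CC(=O)C[C@@H]12 | intermediate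
34 | potassium cross-conjugated dienolate of 33 | CC(C)[C@@H]1CC[C@]3(CO3)[C@H]2C=CC([O-])=C[C@@H]12.[K+] | intermediate
35 | cis-fused 4'-(propan-2-yl)-3',4',4a',8a'-tetrahydro-2'H-spiro[oxirane-2,1'-naphthalen]-6'-yl trifluoromethanesulfonate | CC(C)[C@@H]1CC[C@]3(CO3)[C@H]2C=CC(OS(=O)(=O)C(F)(F)F)=C[C@@H]12 | intermediate
36 | 2-(trimethylsilyl)ethyl cis-fused 4'-(propan-2-yl)-3',4',4a',8a'-tetrahydro-2'H-spiro[oxirane-2,1'-naphthalene]-6'-carboxylate | CC(C)[C@@H]1CC[C@]3(CO3)[C@H]2C=CC(C(=O)OCC[Si](C)(C)C)=C[C@@H]12 | intermediate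
37 | 4-[hydroperoxy(methoxy)methyl] analogue of 38 (hemiperacetal carbon unassigned) | CC(C)[C@@H]1CC[C@]3(CO3)[C@@H](C(OC)OO)[C@H]1/C=C(\C=O)C(=O)OCC[Si](C)(C)C | intermediate
38 | methyl 5-{(1E)-2-formyl-3-oxo-3-[2-(trimethylsilyl)ethoxy]prop-1-en-1-yl}-6-(propan-2-yl)-1-oxaspiro[2.5]octane-4-carboxylate (ester and side chain cis, side chain trans to isopropyl) | CC(C)[C@@H]1CC[C@]3(CO3)[C@@H](C(=O)OC)[C@H]1/C=C(\C=O)C(=O)OCC[Si](C)(C)C | intermediate
39 | methyl 5-{(1E)-2-(hydroxymethyl)-3-oxo-3-[2-(trimethylsilyl)ethoxy]prop-1-en-1-yl}-6-(propan-2-yl)-1-oxaspiro[2.5]octane-4-carboxylate | CC(C)[C@@H]1CC[C@]3(CO3)[C@@H](C(=O)OC)[C@H]1/C=C(\CO)C(=O)OCC[Si](C)(C)C | intermediate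
40 | 2-(trimethylsilyl)ethyl cis-fused 1-oxo-6-(propan-2-yl)-1,5a,6,7,8,9a-hexahydro-3H-spiro[2-benzoxepine-9,2'-oxirane]-4-carboxylate | CC(C)[C@@H]1CC[C@]3(CO3)[C@H]2C(=O)OCC(C(=O)OCC[Si](C)(C)C)=C[C@@H]12 | intermediate
41 | fully protected target (tert-butyldiphenylsilyl and triisopropylsilyl ethers, 2-(trimethylsilyl)ethyl ester) | CC(C)[C@@H]1CC[C@](O)(COC(=O)/C(CO[Si](C(C)C)(C(C)C)C(C)C)=C/[C@H]2C=C(CO[Si](c3ccccc3)(c3ccccc3)C(C)(C)C)CC[C@H]2C(C)C)[C@H]2C(=O)OCC(C(=O)OCC[Si](C)(C)C)=C[C@@H]12 | intermediate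
42 | CNP0361406.6 | CC(C)[C@@H]1CC[C@](O)(COC(=O)/C(=C/[C@H]2C=C(CO)CC[C@H]2C(C)C)CO)[C@H]2C(=O)OCC(C(=O)O)=C[C@@H]12 | target

Total step count: 23 steps.
Longest linear sequence: 14 steps (steps 1–10, 12, 13, 22, 23).

Steps most likely to fail

Step 8. The conjugated boron ketene acetal may rearrange slowly, hydrolyse before it rearranges, or pass through the two enantiomeric chair transition states with little discrimination, so that conversion or enantiomeric purity is poor. The fallback for step 8 gives up asymmetric induction and resolves instead; it sets out from 12 and comes back at 14. LiN(i-Pr)2, t-BuMe2SiCl and HMPA in THF at −78 °C should convert 12 into the tert-butyldimethylsilyl ketene acetal F1 of the lactone. Warming in toluene to 60 °C should contract it to the racemic cis tert-butyldimethylsilyl ester F2 by the same chair-like rearrangement. Mild aqueous acid should then give the racemic cis acid, that is 14 together with its enantiomer F3 in equal amounts. Crystallisation with 1-phenylethanamine (the enantiomer whose salt with 14 crystallises first) should give the 1-phenylethanaminium salt F4 of 14, and acidification returns the route at 14.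

Step 20. The primary ozonide may fragment the other way, giving the ester at the wrong terminus, or ozone may also cleave the acrylate olefin. The fallback for step 20 separates cleavage from differentiation; it sets out from 36 and comes back at 40, bypassing 38 and 39. Osmium tetroxide (OsO4, catalytic) with N-methylmorpholine N-oxide should dihydroxylate only the electron-rich disubstituted olefin to the cis-diol F5 of the diene ester, and NaIO4 in aqueous THF should cleave this to the dialdehyde F6 without touching the epoxide. NaBH4 with CeCl3·7H2O in EtOH/H2O at −15 °C should reduce only the conjugated 2-formylacrylate aldehyde, the saturated ring aldehyde being masked in the flask as its hydrate or hemiacetal. The resulting allylic alcohol should close on the ring aldehyde to the seven-membered lactol F7 on work-up. Oxidation with catalytic (n-Pr4N)RuO4 and N-methylmorpholine N-oxide returns the route at 40.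

Step 7. Closure of the ten-membered ring may lose to intermolecular esterification (oligomers), and the phosphonium-activated allylic alcohol may react at the wrong allylic terminus. The fallback for step 7 replaces in-situ alcohol activation by a preformed allylic halide and a templating cation; it sets out from 11 and comes back at 12. N-Chlorosuccinimide and Me2S in CH2Cl2 at −20 °C should convert the allylic alcohol selectively into the (3E,7E)-9-chloro acid F8 without allylic transposition. Intramolecular carboxylate alkylation (Cs2CO3, DMF, 0.002 M, 60 °C) returns the route at 12.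

Further compounds

F1 | step 8 | tert-butyldimethylsilyl ketene acetal of 12 (2-silyloxy-2,4,8-triene with C-4 cis to O-1; no stereocentre) | CC(C)(C)[Si](c1ccccc1)(c1ccccc1)OC/C1=C/C=C(/O[Si](C)(C)C(C)(C)C)OC/C(C)=C/CC1
F2 | step 8 | tert-butyldimethylsilyl ester of the racemic cis acid (formed as the racemate; the (1S,6R) enantiomer is drawn) | CC(C)(C)[Si](C)(C)OC(=O)[C@H]1C=C(CO[Si](c2ccccc2)(c2ccccc2)C(C)(C)C)CC[C@H]1C(C)=C
F3 | step 8 | (1R,6S)-3-({[tert-butyl(diphenyl)silyl]oxy}methyl)-6-(prop-1-en-2-yl)cyclohex-2-ene-1-carboxylic acid (enantiomer of 14) | OC(=O)[C@@H]1C=C(CO[Si](c2ccccc2)(c2ccccc2)C(C)(C)C)CC[C@@H]1C(C)=C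
F4 | step 8 | 1-phenylethanaminium salt of 14 (single diastereomer; amine stereocentre left unspecified in the SMILES) | [O-]C(=O)[C@H]1C=C(CO[Si](c2ccccc2)(c2ccccc2)C(C)(C)C)CC[C@H]1C(C)=C.CC([NH3+])c1ccccc1
F5 | step 20 | 7',8'-dihydroxy-7',8'-dihydro derivative of 36 (cis-diol; carbinol configurations not assigned, both centres are destroyed) | CC(C)[C@@H]1CC[C@]3(CO3)[C@H]2C(O)C(O)C(C(=O)OCC[Si](C)(C)C)=C[C@@H]12
F6 | step 20 | 2-(trimethylsilyl)ethyl (2E)-2-formyl-3-[4-formyl-6-(propan-2-yl)-1-oxaspiro[2.5]octan-5-yl]prop-2-enoate (ring configuration as in 38) | CC(C)[C@@H]1CC[C@]3(CO3)[C@@H](C=O)[C@H]1/C=C(\C=O)C(=O)OCC[Si](C)(C)C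
F7 | step 20 | 1-hydroxy (lactol) analogue of 40 (anomeric carbon not assigned) | CC(C)[C@@H]1CC[C@]3(CO3)[C@H]2C(O)OCC(C(=O)OCC[Si](C)(C)C)=C[C@@H]12
F8 | step 7 | (3E,7E)-4-({[tert-butyl(diphenyl)silyl]oxy}methyl)-9-chloro-8-methylnona-3,7-dienoic acid | CC(C)(C)[Si](c1ccccc1)(c1ccccc1)OC/C(CC/C=C(\C)CCl)=C/CC(O)=O
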